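Its constants are assumed; what happens was integrated by code.

Compare how the complex with two exchanged fills and drains in the four vessels.

    starting complex + incoming ligand → leaving ligand + complex with one exchanged (k1 = 3.1 M⁻¹ s⁻¹)
    complex with one exchanged + incoming ligand → leaving ligand + complex with two exchanged (k2 = 0.40 M⁻¹ s⁻¹)
    complex with two exchanged + incoming ligand → leaving ligand + complex with three exchanged (k3 = 2.6 M⁻¹ s⁻¹)
    complex with three exchanged + incoming ligand → leaving ligand + complex with four exchanged (k4 = 1.9 M⁻¹ s⁻¹)
    complex with two exchanged ⇌ isomer of the product (K5 = 0.47, k5 = 0.011 s⁻¹)

| flask | starting complex | incoming ligand | remark | time |
|---|---|---|---|---|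
| epsilon | 0.011 M | 0.0121 M | one stirred flow tank at steady state, fed with the mixture as stated, mean residence time 2.0 min |  |
| eta | 0.011 M (fed, over 2.00 min) | 0.0121 M | all but starting complex at the start; starting complex goes in evenly over 2.00 min, the run ends at 2.0 min | 2.0 min |
| beta | 0.011 M | 0.0121 M | everything together in a closed stirred flask, run for 2.0 min | 2.0 min |
| theta | 0.011 M | 0.0121 M | a tube with plug flow, the mixed feed as stated, residence time 2.0 min | 2.0 min |

1. the set-up with the highest amount of complex with two exchanged at the outlet or at the end, in percent of the starting complex put in ("none" if the first two lie within 2 percentage points) (epsilon / eta / beta / theta / none)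
2. amount of complex with two exchanged at the outlet or at the end, in percent of the starting complex put in, epsilon
3. amount of complex with two exchanged at the outlet or at the end, in percent of the starting complex put in, eta
4. amount of complex with two exchanged at the outlet or at the end, in percent of the starting complex put in, beta
5. amount of complex with two exchanged at the outlet or at the end, in percent of the starting complex put in, theta

- the stated concentrations are those of everything mixed, before any reaction; amounts are the same in each set-up
- the feed brings no volume worth counting
- run time (eta): 2.0 min

1. The ratio of complex with two exchanged to complex with one exchanged is what I watch. At the crossing ratio, k2/k3 = 0.154, the second exchange fills exactly as fast as the third drains. This is a selectivity factor of the two steps. The incoming ligand cancels, as it enters both rates.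

2. Turn the question round. A closed flask and a plug-flow tube give each portion the same 2.0 min, so they tie. A winner must therefore be the tank or the dosed run, standing 2 percentage points above that pair.

3. I hold the ligand at its charged level and count forward isomerisation with no return. With the first exchange taken as instant, the closed flask then keeps 0.559 of the charge as complex with one exchanged, at a ratio of 0.114. That gives 6.38%.

4. The tank keeps 0.518 as complex with one exchanged. Washout adds to its drain, so its ratio is 0.0953. That gives 4.93%.

5. Merely to draw level, the tank needs a ratio of 0.123, which is more than it has. On this reckoning it stands 1.4 points below the closed flask.

6. Late portions of the dosed run sit for less time, so I commit to a bound: 6.38%. My call is none.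

7. The forecast gives 3.6%, 4.1%, 5.3% and 5.3%, and calls none. Its closed figure is lower than mine. It says: “The top two set-ups are identical and the others are also only a point or two behind”.

8. The runs give 3.62% in the tank, 3.80% dosed, 4.99% closed and 4.99% in the tube, so the call is none. The tank holds 49.8% of its charge as complex with one exchanged. Its ratio reads 0.0728, about half the crossing ratio. The closed flask left for 20.0 min holds 6.18% of its charge as complex with two exchanged, and at the crossing ratio that amount goes with 40.2% of the charge as complex with one exchanged.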